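# Proposed total synthesis of CNP0137407.7 by a ring-forming double allylboration

## Analysis of the target

Target 31 is a germacranolide: a ten-membered carbocycle (C1–C10, with C14 on C10 and C15 on C4) cis-fused at C6–C7 to an α-methylene-γ-butyrolactone (C11–C13, closed on O6). The ring carries two Z trisubstituted alkenes, C1=C10 and C4=C5, and five stereocentres: C3 (acetate, S), C6 (S), C7 (R), C8 (free hydroxyl, S) and C9 (S). C9 is esterified with (2S,3R)-2,3-dimethyloxirane-2-carboxylic acid, the cis-dimethyl epoxide that corresponds to tiglic acid. C6 to C9 are contiguous: H6 and H7 are cis, the C7–C11 bond is anti to O8 along the C6–C9 zigzag, and O8 and O9 are syn. C3 is isolated from this block by the C4=C5 alkene on one side and by C2–C1=C10 on the other. The sensitive groups are the exocyclic enoate (a Michael acceptor), two allylic esters, the epoxide, and the free C8 hydroxyl, which sits next to the C9 ester (acyl shift) and γ to C12 (lactone migration from O6 to O8 under base). The difficulty is a medium ring with two Z trisubstituted alkenes, oxygen on five of its ten carbons and three hydroxyls that must be told apart, all without strong base once the lactone exists. The strategy rests on one feature: the C3–O and C9–O bonds are 1,5-related across the Z-2-methyl-2-ene unit C2–C1=C10(C14), which is the pattern a γ-boryl allylborane leaves when it reacts with two aldehydes. If both aldehydes sit on one lactone, the same reaction closes the ten-membered ring.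

## Retrosynthetic reasoning

**Acyl groups and the C8 silyl ether.** Target 31 is traced back to silyl ether 30, then by cutting the C9 ester C–O bond to alcohol 28 and epoxy acid 27, and by removing the C3 acetate to diol 23. The esters go on last because they are the most base-labile groups. O8 stays silylated to the very end, so that it can neither take over the lactone nor receive the C9 acyl group. The forward steps must distinguish O3 from O9 (O9 is flanked by the silyloxy-bearing C8 and the fully substituted C10) and must free O8 without base.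

**C9–C10 and C2–C3 (key disconnection).** Diol 23 is cut at both bonds that flank the C1=C10 alkene. Each bond ends at a carbinol carbon, and the four carbons between them (C10, C14, C1, C2) are the allyl unit of a bifunctional reagent. The cut gives lactone dialdehyde 15 and allylborane 20. One operation then has to deliver the ring, two C–C bonds, the C3 and C9 stereocentres and the Z C1=C10 alkene. No other pair of cuts removes the medium ring and both remote carbinols at once. Forward, the dialkylborane end of 20 must choose the C9 aldehyde over the C3 enal, and the allylboronate it leaves at C10 must then reach the enal intramolecularly.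

**The reagent.** Reagent 20 is cut at its C–B(isopinocampheyl) bond to allene 17 and borane 19 (hydroboration). Allene 17 goes back by an SN2′ C–B bond formation to carbonate 16 and so to alcohol 5. Borane 19 comes from pinene 18.

**C3–C4 and the oxidation states at C3 and C9.** Dialdehyde 15 is taken back to diol 14, so that both aldehydes arise in one oxidation. Diol 14 is cut at the C3–C4 bond to alkenyl iodide 13, which lets C3 enter late as a hydroxymethyl group with retention of the Z geometry. Iodide 13 comes from bis-silyl ether 12, diol 11 and acetonide 10 by protecting-group exchange; these steps leave O8 silylated and O9 free.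

**C6–C7 and O6–C12.** Lactone 10 is cut at the C6–C7 bond and the lactone C–O bond to allylic bromide 4 and enal 8. One Barbier-type allylation with lactonisation creates the methylene lactone and both ring stereocentres. C8 is carried in from the chiral pool: bromide 4 goes back through adduct 3 (C7–C11 bond) to aldehyde 1 and acrylate 2. Enal 8 comes from iodo alcohol 7 and alcohol 5. The forward reaction must give the 6,7-syn adduct (cis lactone) and the correct face of C7 relative to C8.

**The side chain.** Acid 27 comes from epoxy alcohol 26 by oxidation, 26 from allylic alcohol 25 by asymmetric epoxidation (both epoxide centres in one step), and 25 from acid 24.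

## Alternatives that were turned down

**Alternative 1:** The disconnection is the lactone C–O bond (O6–C12) on a cyclopentene template that carries C6, C7 and C8, with the two alkene carbons as the future C5 and C9. In the forward key step a serine hydrolase would remove one of two enantiotopic acetates of a meso, all-cis substrate, and the freed hydroxyl would close onto a pendant methyl ester to give bicyclic lactone A1. In its favour: it is catalytic and scalable, and the all-cis C6/C7/C8 triad of the target is fixed by the meso geometry, so the enzyme only has to choose the enantiomer. On this point it is stronger than the chosen route, where the C7 configuration depends on substrate-controlled facial selection in step 5. Against it: the step forms none of the ring C–C bonds, neither trisubstituted alkene, and neither C3 nor C9. After opening the cyclopentene, two aldehydes (C5 and C9) would have to be differentiated and extended, the methylene group added to the lactone by enolate chemistry, and the ten-membered ring still closed. It therefore solves what the chosen route reaches at lactone 10 in a similar number of steps and leaves the medium ring open. In its place the chosen strategy offers the ring, two C–C bonds, C3, C9 and the C1=C10 geometry from one operation.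

**Alternative 2:** The disconnection is the pair of C–O bonds at C3 and C6, traced back to a conjugated diene spanning C3–C6 inside a preformed ten-membered ring. In the forward key step a photosensitised [4+2] oxygenation would give endoperoxide A2; O–O reduction, lactonisation of O6 onto C12 and acetylation of O3 would follow. In its favour: one step places both oxygens on one face and forces the C4=C5 alkene to be cis. On certainty of that alkene geometry and on redox economy it is stronger than the chosen strategy, which sets the Z C4=C5 alkene in an open-chain precursor and has to carry it through. Against it: it presupposes the ring. A ten-membered triene with an s-cis-capable diene, the epoxy ester and the acrylate has to be made first, so the hardest problem is moved upstream unsolved. The face of attack would be set by the conformation of the macrocycle, with no clear bias from C7–C9. The electron-rich C1=C10 alkene, with allylic hydrogens on C2, C9 and C14, would compete in an ene reaction. It is a functionalisation and not a ring synthesis, and its step economy cannot be judged until a route to its substrate exists. The chosen strategy instead brings O3 in together with the C2–C3 bond that closes the ring.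

**Alternative 3:** The disconnection is a transannular C4–C9 bond, so the ten-membered ring is seen as a fragmented cis-fused decalin. In the forward key step a C9 alkoxide would expel a C5 sulfonate with cleavage of C4–C9 (Grob fragmentation), which forms the C4=C5 alkene and a C9 ketone and releases cyclodecadienone lactone A3. In its favour: the fragmentation is concerted and stereospecific, the alkene geometry follows from the relative configuration of the bicycle, and no high dilution is needed. On reliability of the ring-forming event it is stronger than the chosen strategy. Against it: C9 arrives as a ketone, and its reduction to the 9S alcohol in a flexible ring next to the silyloxy-bearing C8 is an open selectivity question. The strongly basic step meets a lactone and gives a ketone that can epimerise at C8. A3 lacks the methylene group. The bicyclic precursor (quaternary C4, tertiary C9 carbinol, antiperiplanar leaving group, C1=C10 alkene, O3, O8 and the fused lactone) needs a long linear sequence, probably about twice the step count of the chosen route. The chosen strategy accepts an untested ring closure in exchange for a short convergent route that sets C9 directly as the carbinol under reagent control.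

Key step: step 14

Remark on the chemistry: atoms are numbered as in germacranolides (above), and it is assumed that diisopinocampheylborane adds to allene 17 from the side of the methyl group, away from the in-plane dioxaborolane, so that 20 (boronate cis to CH2B) is the kinetic isomer.

## Route

Step 1
Reactants: 1 (R)-2,2-dimethyl-1,3-dioxolane-4-carbaldehyde; 2 methyl acrylate
Product: 3 methyl 2-{[(4R)-2,2-dimethyl-1,3-dioxolan-4-yl](hydroxy)methyl}prop-2-enoate (both carbinol epimers)
Conditions: DABCO (0.5 equiv), 2 (3 equiv), 1,4-dioxane/H2O 1:1, rt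
Reagents that add atoms: none
Why: Morita–Baylis–Hillman reaction; the new carbinol centre is irrelevant because it becomes sp2 in step 2, and the dioxolane centre (the later C8) is not involved; the fast aqueous protocol limits base-induced epimerisation α to the aldehyde.

Step 2
Reactants: 3 methyl 2-{[(4R)-2,2-dimethyl-1,3-dioxolan-4-yl](hydroxy)methyl}prop-2-enoate
Product: 4 methyl (2Z)-2-(bromomethyl)-3-[(4S)-2,2-dimethyl-1,3-dioxolan-4-yl]prop-2-enoate
Conditions: NBS, Me2S, CH2Cl2, 0 °C to rt
Reagents that add atoms: N-bromosuccinimide, O=C1CCC(=O)N1Br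
Why: Corey–Kim-type activation of the hydroxyl as an alkoxysulfonium salt and SN2′ attack of bromide at the terminal methylene; the trisubstituted enoate should form as the Z isomer (dioxolane cis to CH2Br, trans to the ester), the usual thermodynamic outcome for such adducts; the neutral medium spares the acetonide.

Step 3
Reactants: 5 but-2-yn-1-ol
Product: 7 (2Z)-3-iodobut-2-en-1-ol, via cyclic vinylalanate 6 (not isolated)
Conditions: NaAlH2(OCH2CH2OMe)2, THF, 0 °C to rt; then EtOAc; then I2, THF, −78 to 0 °C
Reagents that add atoms: iodine, II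
Why: hydroxyl-directed trans-hydroalumination places aluminium on C3 inside the five-membered alanate 6, and iodinolysis with retention should give only the Z iodide; a standard preparation.

Step 4
Reactants: 7 (2Z)-3-iodobut-2-en-1-ol
Product: 8 (2Z)-3-iodobut-2-enal
Conditions: MnO2 (activated, excess), CH2Cl2, rt, dark; used at once
Reagents that add atoms: none
Why: heterogeneous allylic oxidation under neutral conditions, with no acid or base to isomerise the Z β-iodo enal.

Step 5
Reactants: 4 methyl (2Z)-2-(bromomethyl)-3-[(4S)-2,2-dimethyl-1,3-dioxolan-4-yl]prop-2-enoate; 8 (2Z)-3-iodobut-2-enal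
Product: 10 (4S,5R)-4-[(4S)-2,2-dimethyl-1,3-dioxolan-4-yl]-5-[(1Z)-2-iodoprop-1-en-1-yl]-3-methylideneoxolan-2-one, via syn hydroxy ester 9 (not isolated)
Conditions: In powder (1.5 equiv), THF/H2O 1:1, rt; then PPTS (cat.), toluene, 50 °C
Reagents that add atoms: none
Why: Barbier-type 2-(alkoxycarbonyl)allylation: the allylindium from 4 should add through its γ-carbon (C7) to the aldehyde carbon (C6) in a six-membered chair in which the dioxolanyl group, cis to CH2In, is axial, giving the 6,7-syn adduct 9 and hence the cis lactone. The face of C7 is set by the adjacent dioxolane centre: with H8 in the alkene plane (A(1,3) strain) the aldehyde is expected to bond anti to the C8–C9 bond, past the ring oxygen, which gives the configuration drawn. Acid then closes the γ-lactone (5-exo-trig) with loss of methanol.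

Step 6
Reactants: 10 (4S,5R)-4-[(4S)-2,2-dimethyl-1,3-dioxolan-4-yl]-5-[(1Z)-2-iodoprop-1-en-1-yl]-3-methylideneoxolan-2-one
Product: 11 (4R,5R)-4-[(1S)-1,2-dihydroxyethyl]-5-[(1Z)-2-iodoprop-1-en-1-yl]-3-methylideneoxolan-2-one
Conditions: AcOH/H2O 4:1, 40 °C
Reagents that add atoms: none
Why: acid hydrolysis of a terminal acetonide; alkenyl iodide and enoate are inert, and mild acid with short exposure is chosen so that the lactone does not move from O6 to the freed O8.

Step 7
Reactants: 11 (4R,5R)-4-[(1S)-1,2-dihydroxyethyl]-5-[(1Z)-2-iodoprop-1-en-1-yl]-3-methylideneoxolan-2-one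
Product: 12 (4S,5R)-4-[(1S)-1,2-bis{[tert-butyl(dimethyl)silyl]oxy}ethyl]-5-[(1Z)-2-iodoprop-1-en-1-yl]-3-methylideneoxolan-2-one
Conditions: TBSOTf (2.5 equiv), 2,6-lutidine, CH2Cl2, −78 to 0 °C
Reagents that add atoms: tert-butyldimethylsilyl trifluoromethanesulfonate, CC(C)(C)[Si](C)(C)OS(=O)(=O)C(F)(F)F
Why: the silyl triflate with a hindered, non-nucleophilic base covers the hindered C8 hydroxyl as well as the primary one, without a nucleophile or strong base that could attack the enoate or shift the lactone.

Step 8
Reactants: 12 (4S,5R)-4-[(1S)-1,2-bis{[tert-butyl(dimethyl)silyl]oxy}ethyl]-5-[(1Z)-2-iodoprop-1-en-1-yl]-3-methylideneoxolan-2-one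
Product: 13 (4S,5R)-4-[(1S)-1-{[tert-butyl(dimethyl)silyl]oxy}-2-hydroxyethyl]-5-[(1Z)-2-iodoprop-1-en-1-yl]-3-methylideneoxolan-2-one
Conditions: HF·pyridine, pyridine, THF, 0 °C
Reagents that add atoms: none
Why: primary silyl ethers are cleaved by buffered HF·pyridine much faster than secondary ones, so O9 should be freed while O8 stays protected.

Step 9
Reactants: 13 (4S,5R)-4-[(1S)-1-{[tert-butyl(dimethyl)silyl]oxy}-2-hydroxyethyl]-5-[(1Z)-2-iodoprop-1-en-1-yl]-3-methylideneoxolan-2-one
Product: 14 (4S,5S)-4-[(1S)-1-{[tert-butyl(dimethyl)silyl]oxy}-2-hydroxyethyl]-5-[(1Z)-3-hydroxy-2-methylprop-1-en-1-yl]-3-methylideneoxolan-2-one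
Conditions: Bu3SnCH2OH (1.5 equiv), Pd(PPh3)4 (10 mol%), toluene, 80 °C
Reagents that add atoms: (tributylstannyl)methanol, CCCC[Sn](CCCC)(CCCC)CO
Why: Stille coupling: oxidative addition of the alkenyl iodide to zerovalent palladium and transfer of the hydroxymethyl group from tin both proceed with retention, so C3 enters cis to C6 (Z alkene); the neutral medium tolerates the free hydroxyl, the silyl ether and the enoate.

Step 10
Reactants: 14 (4S,5S)-4-[(1S)-1-{[tert-butyl(dimethyl)silyl]oxy}-2-hydroxyethyl]-5-[(1Z)-3-hydroxy-2-methylprop-1-en-1-yl]-3-methylideneoxolan-2-one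
Product: 15 (2S)-2-{[tert-butyl(dimethyl)silyl]oxy}-2-{(2S,3S)-2-[(1Z)-2-methyl-3-oxoprop-1-en-1-yl]-4-methylidene-5-oxooxolan-3-yl}acetaldehyde
Conditions: Dess–Martin periodinane (3 equiv), NaHCO3, CH2Cl2, 0 °C to rt; used crude
Reagents that add atoms: none
Why: Dess–Martin oxidation of both primary hydroxyls in one operation under buffered, non-basic conditions, which should preserve the Z enal and the C8 centre α to the new aldehyde.

Step 11
Reactants: 5 but-2-yn-1-ol
Product: 16 but-2-yn-1-yl methyl carbonate
Conditions: ClCO2Me, pyridine, CH2Cl2, 0 °C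
Reagents that add atoms: methyl chloroformate, COC(=O)Cl
Why: acylation of the propargylic alcohol; the carbonate is the leaving group for the SN2′ borylation.

Step 12
Reactants: 16 but-2-yn-1-yl methyl carbonate
Product: 17 2-(buta-2,3-dien-2-yl)-4,4,5,5-tetramethyl-1,3,2-dioxaborolane
Conditions: B2pin2, CuOt-Bu (10 mol%), Xantphos (10 mol%), THF, 50 °C
Reagents that add atoms: bis(pinacolato)diboron, CC1(C)OB(OC1(C)C)B1OC(C)(C)C(C)(C)O1
Why: copper-catalysed γ-selective (SN2′) substitution of a propargylic carbonate by a borylcopper species: boron goes to the methyl-bearing alkyne carbon and the carbonate leaves, giving the 1,1-disubstituted allene; the methoxide released turns the catalyst over.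

Step 13
Reactants: 18 (+)-α-pinene
Product: 19 (−)-diisopinocampheylborane, bis[(1R,2S,3R,5R)-2,6,6-trimethylbicyclo[3.1.1]heptan-3-yl]borane
Conditions: BH3·SMe2 (1 equiv), 18 (2.2 equiv), THF, 0 °C; crystallised at 0 °C
Reagents that add atoms: borane–dimethyl sulfide, C[S+](C)[BH3-]
Why: hydroboration of the trisubstituted alkene from the face opposite the gem-dimethyl bridge stops at the dialkylborane; crystallisation in the presence of excess 18 should give material of high enantiomeric purity.

Step 14
Reactants: 15 (2S)-2-{[tert-butyl(dimethyl)silyl]oxy}-2-{(2S,3S)-2-[(1Z)-2-methyl-3-oxoprop-1-en-1-yl]-4-methylidene-5-oxooxolan-3-yl}acetaldehyde; 17 2-(buta-2,3-dien-2-yl)-4,4,5,5-tetramethyl-1,3,2-dioxaborolane; 19 (−)-diisopinocampheylborane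
Product: 23 (1(10)Z,4Z)-(3S,6S,7S,8S,9S)-8-{[tert-butyl(dimethyl)silyl]oxy}-3,9-dihydroxygermacra-1(10),4,11(13)-trien-12,6-olide, via bifunctional allylborane 20 (not isolated), via C9 adduct 21 (not isolated), via cyclic bis-boron ester 22 (not isolated)
Conditions: 17 (1.2 equiv), 19 (1.0 equiv), toluene, −20 to 0 °C; then 15 (1.0 equiv), −78 °C; then dilution with toluene to about 2 mM, −78 to 40 °C; then MeOH, aq. NaHCO3
Reagents that add atoms: none
Why: Proposed new method: hydroboration of the terminal allene bond of 17 gives 20 (methyl trans to CH2B, excess allene leaving no free borane for the enoate), whose dialkylallylborane end should add at −78 °C to the saturated, oxygen-activated C9 aldehyde of 15 in preference to the conjugated, α-methylated C3 enal, through a six-membered chair with the aldehyde substituent and the methyl group equatorial and the boronate axial; this joins C9 to C10 and leaves tertiary allylboronate 21. On dilution and warming, this boronate should allylate the tethered enal through a second chair with allylic transposition, so that the C2–C3 bond, the C1=C10 alkene and the ten-membered ring form together (10-exo-trig closure at the carbonyl carbon, both alkene carbons inside the ring), and mild hydrolysis of 22 gives 23. The closest known reactions are the one-pot double allylboration of two different aldehydes with γ-boryl allyl(diisopinocampheyl)boranes to 1,5-diols, single additions of the γ-methyl reagent, and the Z-selective allylboration of aldehydes by α,α-disubstituted allyl pinacol boronates; a ring-forming version and the methyl-bearing double sequence are not known. C9 (S) is set by the isopinocampheyl groups from (+)-α-pinene, which direct the allyl unit to the Si face of the aldehyde and must override the 8,9-anti preference of the α-silyloxy aldehyde. The transient C10 centre (S) follows from the reagent geometry (methyl anti, boron syn to O9). It is relayed to C3 in the second chair: with the larger C9 chain pseudo-axial and the methyl pseudo-equatorial, as tertiary pinacol boronates prefer and as a cis alkene in a ten-membered ring requires, the enal is attacked on its Si face, so the Z alkene and 3S arise as a pair (the E alkene would come with 3R). The step needs chemoselectivity between the two carbonyls, secured by their different electrophilicity and one equivalent of reagent at −78 °C, and ring closure ahead of intermolecular allylboration, secured by dilution before warming.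

Step 15
Reactants: 24 tiglic acid
Product: 25 (2E)-2-methylbut-2-en-1-ol
Conditions: LiAlH4, Et2O, 0 °C to rt
Reagents that add atoms: none
Why: hydride reduction of the acid to the allylic alcohol (1,2-reduction) with the E geometry unchanged.

Step 16
Reactants: 25 (2E)-2-methylbut-2-en-1-ol
Product: 26 [(2R,3R)-2,3-dimethyloxiran-2-yl]methanol
Conditions: Ti(Oi-Pr)4 (10 mol%), D-(−)-diethyl tartrate (12 mol%), t-BuOOH, 4 Å molecular sieves, CH2Cl2, −20 °C
Reagents that add atoms: tert-butyl hydroperoxide, CC(C)(C)OO
Why: Katsuki–Sharpless asymmetric epoxidation; D-(−)-tartrate delivers oxygen to the face that gives the (2R,3R) epoxy alcohol, and the E alkene fixes the cis relation of the two methyl groups.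

Step 17
Reactants: 26 [(2R,3R)-2,3-dimethyloxiran-2-yl]methanol
Product: 27 (2S,3R)-2,3-dimethyloxirane-2-carboxylic acid
Conditions: RuCl3·xH2O (3 mol%), NaIO4 (4 equiv), MeCN/CCl4/H2O 2:2:3, rt
Reagents that add atoms: sodium periodate, [Na+].[O-]I(=O)(=O)=O; water, O
Why: catalytically generated RuO4 oxidises the primary alcohol to the acid without touching the epoxide; C2 bears no hydrogen and cannot epimerise, and its descriptor changes from R to S only through the change in priorities.

Step 18
Reactants: 23 (1(10)Z,4Z)-(3S,6S,7S,8S,9S)-8-{[tert-butyl(dimethyl)silyl]oxy}-3,9-dihydroxygermacra-1(10),4,11(13)-trien-12,6-olide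
Product: 28 (1(10)Z,4Z)-(3S,6S,7S,8S,9S)-3-(acetyloxy)-8-{[tert-butyl(dimethyl)silyl]oxy}-9-hydroxygermacra-1(10),4,11(13)-trien-12,6-olide
Conditions: Ac2O (1.1 equiv), pyridine, CH2Cl2, −20 to 0 °C
Reagents that add atoms: acetic anhydride, CC(=O)OC(C)=O
Why: the C3 hydroxyl has a methylene neighbour, whereas the C9 hydroxyl lies between the silyloxy-bearing C8 and the fully substituted C10, so acylation with one equivalent of anhydride and no nucleophilic catalyst should take place at O3.

Step 19
Reactants: 27 (2S,3R)-2,3-dimethyloxirane-2-carboxylic acid; 28 (1(10)Z,4Z)-(3S,6S,7S,8S,9S)-3-(acetyloxy)-8-{[tert-butyl(dimethyl)silyl]oxy}-9-hydroxygermacra-1(10),4,11(13)-trien-12,6-olide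
Product: 30 (1(10)Z,4Z)-(3S,6S,7S,8S,9S)-3-(acetyloxy)-8-{[tert-butyl(dimethyl)silyl]oxy}-9-{[(2S,3R)-2,3-dimethyloxiran-2-yl]carbonyloxy}germacra-1(10),4,11(13)-trien-12,6-olide, via mixed anhydride 29 (not isolated)
Conditions: 27, 2,4,6-trichlorobenzoyl chloride, Et3N, toluene, rt; then 28, DMAP (2 equiv), toluene, 0 °C to rt
Reagents that add atoms: none
Why: Yamaguchi esterification: 27 is converted to mixed anhydride 29, from which DMAP transfers the epoxy acyl group to the hindered O9; 27 has no α-hydrogen and cannot epimerise; stoichiometric DMAP and low temperature should keep acylation ahead of silyl migration from O8 to O9 and of conjugate addition of O9 to the enoate.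

Step 20
Reactants: 30 (1(10)Z,4Z)-(3S,6S,7S,8S,9S)-3-(acetyloxy)-8-{[tert-butyl(dimethyl)silyl]oxy}-9-{[(2S,3R)-2,3-dimethyloxiran-2-yl]carbonyloxy}germacra-1(10),4,11(13)-trien-12,6-olide
Product: 31 (1(10)Z,4Z)-(3S,6S,7R,8S,9S)-3-(acetyloxy)-9-{[(2S,3R)-2,3-dimethyloxiran-2-yl]carbonyloxy}-8-hydroxygermacra-1(10),4,11(13)-trien-12,6-olide (target)
Conditions: HF·pyridine, pyridine, THF, 0 °C to rt
Reagents that add atoms: none
Why: fluoride cleavage of the last silyl ether under acidic, pyridine-buffered conditions avoids the basic medium that would promote acyl migration from O9 to O8, lactone migration or epoxide opening; no stereocentre is touched (the C7 descriptor changes from S to R only through the change in priorities).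

## Compound list

1 | (R)-2,2-dimethyl-1,3-dioxolane-4-carbaldehyde | CC1(C)OC[C@H](C=O)O1 | starting material
2 | methyl acrylate | C=CC(=O)OC | starting material
3 | methyl 2-{[(4R)-2,2-dimethyl-1,3-dioxolan-4-yl](hydroxy)methyl}prop-2-enoate (both carbinol epimers) | CC1(C)OC[C@H](C(O)C(=C)C(=O)OC)O1 | intermediate
4 | methyl (2Z)-2-(bromomethyl)-3-[(4S)-2,2-dimethyl-1,3-dioxolan-4-yl]prop-2-enoate | CC1(C)OC[C@H](/C=C(\CBr)C(=O)OC)O1 | intermediate
5 | but-2-yn-1-ol | CC#CCO | starting material
6 | sodium 2,2-bis(2-methoxyethoxy)-3-methyl-2,5-dihydro-1,2-oxaaluminol-2-uide (cyclic vinylalanate, not isolated) | CC1=CCO[Al-]1(OCCOC)OCCOC.[Na+] | intermediate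
7 | (2Z)-3-iodobut-2-en-1-ol | C/C(I)=C/CO | intermediate
8 | (2Z)-3-iodobut-2-enal | C/C(I)=C/C=O | intermediate
9 | methyl (3S,4R,5Z)-3-[(4S)-2,2-dimethyl-1,3-dioxolan-4-yl]-4-hydroxy-6-iodo-2-methylidenehept-5-enoate (not isolated) | C=C(C(=O)OC)[C@@H]([C@@H](O)/C=C(/C)I)[C@H](OC(C)(C)O1)C1 | intermediate
10 | (4S,5R)-4-[(4S)-2,2-dimethyl-1,3-dioxolan-4-yl]-5-[(1Z)-2-iodoprop-1-en-1-yl]-3-methylideneoxolan-2-one | C=C1C(=O)O[C@@H](/C=C(/C)I)[C@H]1[C@H](OC(C)(C)O2)C2 | intermediate
11 | (4R,5R)-4-[(1S)-1,2-dihydroxyethyl]-5-[(1Z)-2-iodoprop-1-en-1-yl]-3-methylideneoxolan-2-one | C=C1C(=O)O[C@@H](/C=C(/C)I)[C@H]1[C@H](O)CO | intermediate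
12 | (4S,5R)-4-[(1S)-1,2-bis{[tert-butyl(dimethyl)silyl]oxy}ethyl]-5-[(1Z)-2-iodoprop-1-en-1-yl]-3-methylideneoxolan-2-one | C=C1C(=O)O[C@@H](/C=C(/C)I)[C@H]1[C@H](O[Si](C)(C)C(C)(C)C)CO[Si](C)(C)C(C)(C)C | intermediate
13 | (4S,5R)-4-[(1S)-1-{[tert-butyl(dimethyl)silyl]oxy}-2-hydroxyethyl]-5-[(1Z)-2-iodoprop-1-en-1-yl]-3-methylideneoxolan-2-one | C=C1C(=O)O[C@@H](/C=C(/C)I)[C@H]1[C@H](O[Si](C)(C)C(C)(C)C)CO | intermediate
14 | (4S,5S)-4-[(1S)-1-{[tert-butyl(dimethyl)silyl]oxy}-2-hydroxyethyl]-5-[(1Z)-3-hydroxy-2-methylprop-1-en-1-yl]-3-methylideneoxolan-2-one | C=C1C(=O)O[C@@H](/C=C(/C)CO)[C@H]1[C@H](O[Si](C)(C)C(C)(C)C)CO | intermediate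
15 | (2S)-2-{[tert-butyl(dimethyl)silyl]oxy}-2-{(2S,3S)-2-[(1Z)-2-methyl-3-oxoprop-1-en-1-yl]-4-methylidene-5-oxooxolan-3-yl}acetaldehyde (lactone dialdehyde) | C=C1C(=O)O[C@@H](/C=C(/C)C=O)[C@H]1[C@H](O[Si](C)(C)C(C)(C)C)C=O | intermediate
16 | but-2-yn-1-yl methyl carbonate | CC#CCOC(=O)OC | intermediate
17 | 2-(buta-2,3-dien-2-yl)-4,4,5,5-tetramethyl-1,3,2-dioxaborolane | C=C=C(C)B1OC(C)(C)C(C)(C)O1 | intermediate
18 | (+)-α-pinene, (1R,5R)-2,6,6-trimethylbicyclo[3.1.1]hept-2-ene | CC1=CC[C@@H]2C[C@H]1C2(C)C | starting material
19 | (−)-diisopinocampheylborane, bis[(1R,2S,3R,5R)-2,6,6-trimethylbicyclo[3.1.1]heptan-3-yl]borane | B([C@@H]1C[C@@H]2C[C@H]([C@H]1C)C2(C)C)[C@@H]1C[C@@H]2C[C@H]([C@H]1C)C2(C)C | intermediate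
20 | 2-[(2E)-4-(diisopinocampheylboranyl)but-2-en-2-yl]-4,4,5,5-tetramethyl-1,3,2-dioxaborolane (boronate cis to CH2B; not isolated) | C/C(B1OC(C)(C)C(C)(C)O1)=C/CB([C@@H]1C[C@@H]2C[C@H]([C@H]1C)C2(C)C)[C@@H]1C[C@@H]2C[C@H]([C@H]1C)C2(C)C | intermediate
21 | (9S,10S) adduct of 15 at C9: O9 diisopinocampheylborinate, C10 bearing methyl, vinyl and the pinacol boronate, C3 enal intact (not isolated) | C=C1C(=O)O[C@@H](/C=C(/C)C=O)[C@H]1[C@H](O[Si](C)(C)C(C)(C)C)[C@@H](OB([C@@H]2C[C@@H]3C[C@H]([C@H]2C)C3(C)C)[C@@H]2C[C@@H]3C[C@H]([C@H]2C)C3(C)C)[C@@](C)(C=C)B2OC(C)(C)C(C)(C)O2 | intermediate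
22 | ten-membered ring product before hydrolysis: 23 with O9 as diisopinocampheylborinate and O3 as pinacol borate (not isolated) | C=C1C(=O)O[C@H]2/C=C(/C)[C@@H](OB3OC(C)(C)C(C)(C)O3)C/C=C(/C)[C@H](OB([C@@H]3C[C@@H]4C[C@H]([C@H]3C)C4(C)C)[C@@H]3C[C@@H]4C[C@H]([C@H]3C)C4(C)C)[C@@H](O[Si](C)(C)C(C)(C)C)[C@@H]12 | intermediate
23 | (1(10)Z,4Z)-(3S,6S,7S,8S,9S)-8-{[tert-butyl(dimethyl)silyl]oxy}-3,9-dihydroxygermacra-1(10),4,11(13)-trien-12,6-olide | C=C1C(=O)O[C@H]2/C=C(/C)[C@@H](O)C/C=C(/C)[C@H](O)[C@@H](O[Si](C)(C)C(C)(C)C)[C@@H]12 | intermediate
24 | tiglic acid, (2E)-2-methylbut-2-enoic acid | C/C=C(\C)C(=O)O | starting material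
25 | (2E)-2-methylbut-2-en-1-ol | C/C=C(\C)CO | intermediate
26 | [(2R,3R)-2,3-dimethyloxiran-2-yl]methanol | OC[C@@]1(C)O[C@@H]1C | intermediate
27 | (2S,3R)-2,3-dimethyloxirane-2-carboxylic acid | OC(=O)[C@@]1(C)O[C@@H]1C | intermediate
28 | 3-O-acetyl derivative of 23, (3S,6S,7S,8S,9S) | C=C1C(=O)O[C@H]2/C=C(/C)[C@@H](OC(C)=O)C/C=C(/C)[C@H](O)[C@@H](O[Si](C)(C)C(C)(C)C)[C@@H]12 | intermediate
29 | (2S,3R)-2,3-dimethyloxirane-2-carboxylic 2,4,6-trichlorobenzoic anhydride (not isolated) | O=C(OC(=O)[C@@]1(C)O[C@@H]1C)c1c(Cl)cc(Cl)cc1Cl | intermediate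
30 | 8-O-tert-butyldimethylsilyl ether of the target, (3S,6S,7S,8S,9S) | C=C1C(=O)O[C@H]2/C=C(/C)[C@@H](OC(C)=O)C/C=C(/C)[C@H](OC(=O)[C@@]3(C)O[C@@H]3C)[C@@H](O[Si](C)(C)C(C)(C)C)[C@@H]12 | intermediate
31 | (1(10)Z,4Z)-(3S,6S,7R,8S,9S)-3-(acetyloxy)-9-{[(2S,3R)-2,3-dimethyloxiran-2-yl]carbonyloxy}-8-hydroxygermacra-1(10),4,11(13)-trien-12,6-olide | C=C1C(=O)O[C@H]2/C=C(/C)[C@@H](OC(C)=O)C/C=C(/C)[C@H](OC(=O)[C@@]3(C)O[C@@H]3C)[C@@H](O)[C@@H]12 | target

## Step count and least certain steps

Total: 20 steps. Longest linear sequence: 12 steps (1, 2, 5, 6, 7, 8, 9, 10, 14, 18, 19, 20) from aldehyde 1.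

**Step 14 (key step, proposed new method).** Three things can go wrong.
- The first allylboration may occur at the C3 enal, or at both carbonyls, if the α-silyloxy, β-branched C9 aldehyde proves too hindered for a reagent that must form a fully substituted carbon next to it.
- The hindered tertiary boronate may fail to close the ring, reacting intermolecularly or not at all, because a ten-membered bicyclic transition state carries transannular strain.
- Facial control at C9 may erode, because reagent and substrate preferences are opposed.

Fallback, with known reaction types and a different ring closure: it sets out from iodide 13 and returns at 23. Dess–Martin oxidation of 13 gives aldehyde F1, which has only one carbonyl group. Allylboration with 20 (made as in step 14) gives tertiary boronate F2, which is not isolated but treated with monomeric formaldehyde; this intermolecular allylboration with the least hindered aldehyde should give, after hydrolysis, the (Z)-homoallylic diol F3. Selective oxidation of its primary hydroxyl (TEMPO, PhI(OAc)2) gives hydroxy aldehyde F4. A Nozaki–Hiyama–Kishi reaction (CrCl2, NiCl2 cat., DMSO/THF, high dilution) then adds the C4 alkenylchromium to the C3 aldehyde and closes the ten-membered ring at C3–C4. In this variant the C3 configuration rests on the conformation of the closing ring instead of on chirality transfer.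

**Step 5.** The sense or level of 1,2-induction from the dioxolane centre at C7 is the least secure selectivity outside the key step, because it rests on a conformational model and coordination of indium by the acetal oxygen could favour the other rotamer. Loss of the allyl unit by 1,4-elimination of the γ-oxygen is a second possible failure. Fallback: it sets out from adduct 3 and returns at lactone 10. Acetylation of 3 gives acetate F5; copper-mediated SN2′ borylation (B2pin2, CuCl, LiCl, KOAc, DMF) gives allylboronate F6 with the dioxolane cis to CH2B. Its allylboration of 8 (Sc(OTf)3 cat., toluene, −78 °C to rt) runs through a closed chair without a free allylmetal and without metal chelation, and acid lactonisation of the resulting 9 gives 10.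

**Step 9.** The slow transfer of the hydroxymethyl group may let the alkenylpalladium intermediate be diverted into the neighbouring exocyclic enoate, and zerovalent palladium at 80 °C may ionise the allylic lactone C6–O bond of the product. Fallback without palladium: it sets out from 13 and returns at 14 with no new compound. The alkenyl iodide is hydroxymethylated by a Nozaki–Hiyama–Kishi addition to paraformaldehyde (CrCl2, NiCl2 cat., DMF), which tolerates the enoate and the free hydroxyl.

**Step 18.** Discrimination between the two secondary allylic hydroxyls may be incomplete, giving acetylation at O9 or at both. Fallback, which reverses the order of the two acylations: it sets out from 23 and returns at 30. The more sterically demanding triethylsilyl chloride (imidazole, −40 °C) should select O3 and give silyl ether F7. Yamaguchi esterification with 27 (via 29) gives ester F8. The triethylsilyl group is removed in the presence of the secondary tert-butyldimethylsilyl ether (PPTS, MeOH, 0 °C) to give alcohol F9, whose only free hydroxyl is acetylated (Ac2O, pyridine, DMAP) to give 30.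

## Further compounds

F1 | step 14 | (2S)-2-{[tert-butyl(dimethyl)silyl]oxy}-2-{(2R,3S)-2-[(1Z)-2-iodoprop-1-en-1-yl]-4-methylidene-5-oxooxolan-3-yl}acetaldehyde | C=C1C(=O)O[C@@H](/C=C(/C)I)[C@H]1[C@H](O[Si](C)(C)C(C)(C)C)C=O
F2 | step 14 | adduct of F1 and 20: O9 diisopinocampheylborinate with C10 bearing methyl, vinyl and the pinacol boronate (9S,10S; not isolated) | C=C1C(=O)O[C@@H](/C=C(/C)I)[C@H]1[C@H](O[Si](C)(C)C(C)(C)C)[C@@H](OB([C@@H]2C[C@@H]3C[C@H]([C@H]2C)C3(C)C)[C@@H]2C[C@@H]3C[C@H]([C@H]2C)C3(C)C)[C@@](C)(C=C)B2OC(C)(C)C(C)(C)O2
F3 | step 14 | (4S,5R)-4-[(1S,2S,3Z)-1-{[tert-butyl(dimethyl)silyl]oxy}-2,6-dihydroxy-3-methylhex-3-en-1-yl]-5-[(1Z)-2-iodoprop-1-en-1-yl]-3-methylideneoxolan-2-one | C=C1C(=O)O[C@@H](/C=C(/C)I)[C@H]1[C@H](O[Si](C)(C)C(C)(C)C)[C@@H](O)/C(C)=C\CCO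
F4 | step 14 | aldehyde from F3 by oxidation of the primary hydroxyl (C3 aldehyde, C9 hydroxyl, C4 iodide) | C=C1C(=O)O[C@@H](/C=C(/C)I)[C@H]1[C@H](O[Si](C)(C)C(C)(C)C)[C@@H](O)/C(C)=C\CC=O
F5 | step 5 | methyl 2-{(acetyloxy)[(4R)-2,2-dimethyl-1,3-dioxolan-4-yl]methyl}prop-2-enoate | CC1(C)OC[C@H](C(OC(C)=O)C(=C)C(=O)OC)O1
F6 | step 5 | methyl (2E)-3-[(4S)-2,2-dimethyl-1,3-dioxolan-4-yl]-2-[(4,4,5,5-tetramethyl-1,3,2-dioxaborolan-2-yl)methyl]prop-2-enoate | CC1(C)OC[C@H](/C=C(\CB2OC(C)(C)C(C)(C)O2)C(=O)OC)O1
F0 | step 9 | none | none
F7 | step 18 | 3-O-triethylsilyl ether of 23 | C=C1C(=O)O[C@H]2/C=C(/C)[C@@H](O[Si](CC)(CC)CC)C/C=C(/C)[C@H](O)[C@@H](O[Si](C)(C)C(C)(C)C)[C@@H]12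
F8 | step 18 | 3-O-triethylsilyl-9-O-[(2S,3R)-2,3-dimethyloxirane-2-carbonyl] derivative of 23 | C=C1C(=O)O[C@H]2/C=C(/C)[C@@H](O[Si](CC)(CC)CC)C/C=C(/C)[C@H](OC(=O)[C@@]3(C)O[C@@H]3C)[C@@H](O[Si](C)(C)C(C)(C)C)[C@@H]12
F9 | step 18 | 9-O-[(2S,3R)-2,3-dimethyloxirane-2-carbonyl] derivative of 23 with free C3 hydroxyl | C=C1C(=O)O[C@H]2/C=C(/C)[C@@H](O)C/C=C(/C)[C@H](OC(=O)[C@@]3(C)O[C@@H]3C)[C@@H](O[Si](C)(C)C(C)(C)C)[C@@H]12
A1 | alternative 1 | all-cis 4-(acetyloxy)-3,3a,4,6a-tetrahydro-2H-cyclopenta[b]furan-2-one (cis-fused bicyclic lactone with C8 acetate) | C1C(=O)O[C@H]2C=C[C@@H](OC(C)=O)[C@@H]12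
A2 | alternative 2 | C3,C6-endoperoxide of the ten-membered methyl 12-oate with free C8 hydroxyl and the C9 epoxy ester | C=C(C(=O)OC)[C@H]1[C@@H]2/C=C(/C)[C@@H](OO2)C/C=C(/C)[C@H](OC(=O)[C@@]3(C)O[C@@H]3C)[C@H]1O
A3 | alternative 3 | (1(10)Z,4Z)-3-[(4-methoxybenzyl)oxy]-8-{[tert-butyl(dimethyl)silyl]oxy}-9-oxogermacra-1(10),4-dien-12,6-olide | C1C(=O)O[C@H]2/C=C(/C)[C@@H](OCc3ccc(OC)cc3)C/C=C(/C)C(=O)[C@@H](O[Si](C)(C)C(C)(C)C)[C@@H]12
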